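# Synthesis plan for CNP0208815.1: a vinylketene/ynol ether benzannulation route

## The problem

Atoms of the target are numbered as a chromene: O1, C2, C3, C4 (ring B), C4a, C5, C6, C7, C8, C8a (ring A). Ring C is the cyclobutane.

The target is a dearomatised acylphloroglucinol. In ring A the oxygen-bearing carbons C5 (enol OH), C7 (ketone) and C8a (ring ether O1) alternate with the carbon-substituted C4a (bonded to the ring-B ketone C4), C6 (bonded to C3 of an octanoic acid chain) and C8 (quaternary: prenyl plus a cyclobutylmethyl arm). Ring B is a trans-2,3-dimethyl-2,3-dihydropyran-4-one fused across C4a–C8a, and ring C is a cis-1,3-disubstituted 2,2-dimethylcyclobutane with an isopropenyl group.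

The six stereocentres fall into four groups (two in ring C, C8, the side-chain carbon, C2/C3 of ring B) that are too far apart to control one another. Only inside ring B can one centre set the other, because C3 equilibrates to trans once C2 is fixed, so ring C must come from the chiral pool and each other group from a catalyst.

The isopropenylcyclobutane is a latent cyclobutylcarbinyl cation and the prenyl group a latent tertiary cation. Strong Brønsted or Lewis acids (Friedel–Crafts acylation, acid-mediated lactone annulation) are therefore excluded once ring C is attached.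

Ring B opens by retro-oxa-Michael reaction and epimerises at C3 under strong base. The dienone of ring A is a heat- and hydroxide-sensitive vinylogous acid, and the free acid can lactonise on O5 or O7, so dearomatisation must come late and be followed by very little chemistry.

Seen as an aromatic precursor, ring A is a phloroglucinol whose three oxygens have three different fates, so they must be distinguishable from the moment the ring exists.

The enabling feature is that C8, the carbon with the primary alkyl arm, lies between two oxygenated carbons with the third oxygen para. That is the pattern produced when an alkyl-substituted ynol ether (C8, C8a) joins an alkoxy vinylketene (C7, C6, C5, C4a), delivering O7 as free OH, O1 as a silyl ether and O5 as an alkyl ether in one operation.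

## Retrosynthesis

**C8–prenyl bond (24 ⇒ 23 ⇒ 22).** After the trivial return from acid 24 to methyl ester 23, the C8–CH2(prenyl) bond is cut, giving the aromatic phenol 22. Cutting here rather than at the cyclobutylmethyl bond keeps every ring-substitution step on a robust arene and leaves only an ester hydrolysis after dearomatisation. The forward reaction must alkylate C8 rather than C6 or oxygen, and must choose one face of a planar ring with no nearby stereocentre, so it has to be catalyst-controlled.

**Lactone and ethyl ether (22 ⇒ 21 ⇒ 20).** The methyl ester and O7–H of 22 are folded back into the six-membered lactone 21, and the C5 hydroxyl is returned to the ethyl ether of 20. Removing the ethyl group while ring A is still aromatic is preferred to cleaving a vinylogous ester on the dienone, which would need heat or hydroxide on the most fragile intermediate. The forward step can use chelation to the neighbouring C4 ketone, and the same chelate is expected to bring C3 to the trans configuration.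

**Ring B (20 ⇒ 19 ⇒ 18 ⇒ 17 ⇒ 16).** The O1–C2 bond is cut (oxa-Michael), then the C4–C3 bond (addition of an aldehyde C–H across a four-carbon alkyne), then the formyl carbon, then the silyl group on O1. This replaces the usual Friedel–Crafts tigloylation, which ring C would not survive, by neutral steps. The forward ring closure must set C2 by catalyst control, and has only one hydroxyl ortho to the ketone available.

**Side chain (16 ⇒ 15 ⇒ 13 ⇒ 12).** The bond between the future side-chain stereocentre and the pentyl group is cut (conjugate addition of a pentyl organometallic to coumarin 15). The coumarin is then opened at its C=C and ester C–O bonds to salicylaldehyde 13, and the formyl carbon is removed to give phenol 12. Doing this before ring B exists means no ketone is present when the Grignard reagent is used. The free hydroxyl of 12 directs the one-carbon electrophile to the only open ortho position.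

**Ring A (12 ⇒ 6 + 7), the key cut.** Two ring bonds are cut, C7–C8 and C8a–C4a, giving silyl ynol ether 6 and 3-ethoxycyclobutenone 7. Against a classical route from a symmetrical phloroglucinol, this forms the C8–arm connection and three different oxygens at once, and needs no acid. The precursors are an acyclic alkyne and a four-carbon ring; only regiochemistry is asked of the forward reaction.

**Ynol ether and ring C (6 ⇒ 4 ⇒ 3 ⇒ 2 ⇒ 1).** The alkyne carbon bearing the arm is removed (ynolate homologation of ester 4). The isopropenyl CH2 goes back to the ketone of 3, and ester 3 to acid 2. Acid 2 is the oxidative cleavage product of (−)-α-pinene 1, which supplies both ring-C centres with the correct cis relationship and absolute configuration.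

## Roads not taken

**Alternative 1:** Here ring C is built on the arene. The bonds from the gem-dimethyl carbon to the ring CH and from the carbonyl carbon to the ring CH2 of cyclobutanone A1 are cut, leading to the allyl arene A2 and a keteniminium salt generated from a chiral amide such as A3, of the enantiomeric series that gives (S)-A1. The forward step is a [2+2] cycloaddition across the terminal alkene followed by hydrolysis.
- Merits: cheap, symmetrical aromatic material, reliable regiochemistry of the cycloaddition, and no cryogenic ynolate step or special cyclobutenone. In raw-material simplicity it is better than the chosen plan.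
- Weak points: only one ring-C centre is made, and auxiliary control in intermolecular additions to unactivated terminal alkenes is modest. The ketone of A1 must still be turned into a CH–isopropenyl group cis to the arm, next to a quaternary carbon, which costs several steps with uncertain cis/trans control. The two oxygens flanking the arm in A2 are identical, so O7 and O1 would have to be told apart later.
- Comparison: the chosen plan takes both ring-C centres from α-pinene with no stereochemical risk and delivers an arene whose three oxygens are already different.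

**Alternative 2:** Ring B is cut last, at C2–C3 and O1–C8a. A silyl dienol ether, drawn from a propionyl group on C4a and the neighbouring methoxy-bearing C8a, would react with acetaldehyde A5 in a catalysed asymmetric hetero-Diels–Alder reaction with loss of methanol. This gives the enol lactone A4, which is then opened to the target.
- Merits: both ring-B centres are set in one catalyst-controlled step at the very end, so the epimerisable C3 and the retro-oxa-Michael-prone ring never see later base. In this respect it is better than the chosen plan, which must keep steps 14–16 mild.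
- Weak points: the diene is part of a fully substituted, cross-conjugated dienone and is far less reactive than a simple 1-alkoxy-3-siloxy diene. It would need a strong chiral Lewis acid together with a volatile, enolisable aldehyde, in the presence of prenyl and isopropenylcyclobutane groups. The trans outcome depends on enol ether geometry and endo/exo preference that are untested on such a diene. The arene, the quaternary centre and the side chain must all be solved beforehand.
- Comparison: the chosen plan sets C2 by an alkaloid-catalysed oxa-Michael addition on an o-tigloyl phenol, a closely precedented substrate type, while ring A is still aromatic and robust.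

**Alternative 3:** The C6–CH bond and the lactone C–O bond are cut. Phenol A7, which already carries ring B, would react with (E)-oct-2-enal A8 under oxidative N-heterocyclic carbene catalysis: C6 adds to the β-carbon of the unsaturated acyl azolium and O7 is acylated, giving A6. A6 is the same compound as 21 of the present route.
- Merits: one step makes the side-chain skeleton, its stereocentre and the lactone. From phenol 12 this road would reach 21 in about two steps fewer than the sequence used here, a real advantage.
- Weak points: β-alkyl enals are the less selective partners in this annulation. C6 of A7 lies between two free hydroxyls and is deactivated by the C4 ketone, so either O5 or O7 could close the lactone. The amine base and oxidant act on a substrate with the base-sensitive ring B in place.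
- Comparison: the chosen plan spends three steps (6–8) but puts the stereo-determining conjugate addition on coumarin 15, before any ketone exists, using linear alkyl Grignard reagents, the nucleophiles best suited to that catalyst class.

Key step: step 5

Remark: CbCH2 stands for the cis [(1R,3S)-2,2-dimethyl-3-(prop-1-en-2-yl)cyclobutyl]methyl group; in the catalyst-controlled steps 12 and 15 the ligand or alkaloid antipode written is the one assumed to give the required centre, and its mirror image (quinidine for quinine) would be used if the sense proved opposite.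

## Route

Step 1
Reactants: 1 (1S,5S)-(−)-α-pinene
Product: 2 2-[(1R,3R)-3-acetyl-2,2-dimethylcyclobutyl]acetic acid (cis-pinonic acid)
Conditions: RuCl3·xH2O (cat.), NaIO4, EtOAc/MeCN/H2O, rt
Reagents that add atoms: sodium periodate [Na+].[O-]I(=O)(=O)=O; water O
Why: RuO4-catalysed oxidative cleavage of the trisubstituted alkene gives the methyl ketone and the acid; the two former bridgehead carbons are untouched and remain cis on the cyclobutane.

Step 2
Reactants: 2 cis-pinonic acid
Product: 3 ethyl 2-[(1R,3R)-3-acetyl-2,2-dimethylcyclobutyl]acetate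
Conditions: EtI, K2CO3, DMF, rt
Reagents that add atoms: iodoethane CCI
Why: Carboxylate O-alkylation with a weak base at room temperature; the acetyl-bearing ring carbon should not epimerise under these conditions.

Step 3
Reactants: 3 ethyl cis-pinonate
Product: 4 ethyl 2-[(1R,3S)-2,2-dimethyl-3-(prop-1-en-2-yl)cyclobutyl]acetate
Conditions: Ph3PCH3Br, KOtBu, THF, 0 °C to rt
Reagents that add atoms: methyltriphenylphosphonium bromide C[P+](c1ccccc1)(c1ccccc1)c1ccccc1.[Br-]
Why: Wittig methylenation of the methyl ketone with the non-stabilised ylide; addition should outrun enolisation at low temperature, so the cis relationship is kept and the ester is not attacked.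

Step 4
Reactants: 4 ethyl 2-[(1R,3S)-2,2-dimethyl-3-(prop-1-en-2-yl)cyclobutyl]acetate
Product: 6 triisopropyl{[3-((1R,3S)-2,2-dimethyl-3-(prop-1-en-2-yl)cyclobutyl)prop-1-yn-1-yl]oxy}silane, via lithium ynolate 5 (not isolated)
Conditions: CH2Br2, LiTMP, THF, −78 °C; n-BuLi, −78 to 0 °C; TIPSCl, −78 °C to rt
Reagents that add atoms: dibromomethane BrCBr; chlorotriisopropylsilane CC(C)[Si](Cl)(C(C)C)C(C)C
Why: Kowalski ester homologation stopped at the ynolate: LiCHBr2 adds to the ester, and the dibromo ketone enolate undergoes bromine–lithium exchange and 1,2-alkyl shift to ynolate 5, in which the former ester carbon keeps its oxygen. The bulky silyl chloride traps 5 on oxygen, and the isolated alkene is inert to the lithium bases.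

Step 5
Reactants: 6 triisopropylsilyl ynol ether; 7 3-ethoxycyclobut-2-en-1-one
Product: 12 5-ethoxy-2-(CbCH2)-3-(triisopropylsilyloxy)phenol, via vinylketene 8 (not isolated), via vinylcyclobutenone 9 (not isolated), via dienylketene 10 (not isolated), via cyclohexadienone 11 (not isolated)
Conditions: toluene, 80 °C then 110 °C, sealed tube
Reagents that add atoms: none
Why: On heating, 7 undergoes four-electron electrocyclic ring opening to vinylketene 8. The ketene C=C bond adds to the electron-rich triple bond of 6 in a [2+2] cycloaddition: the nucleophilic, alkyl-bearing alkyne carbon bonds to the ketene carbonyl carbon and the oxygen-bearing alkyne carbon to the ketene α-carbon, giving cyclobutenone 9. Four-electron opening of 9 gives dienylketene 10, whose thermal six-electron (disrotatory) electrocyclisation closes the six-membered carbocycle 11, and tautomerisation gives phenol 12. The closest known reaction type is the Danheiser benzannulation of cyclobutenones with siloxyalkynes, which gives resorcinol monosilyl ethers. No stereocentre is formed (C4 of 9 is transient) and the two ring-C centres are not involved. The step needs regioselectivity, which the polarity of ketene and ynol ether secures, so that OH and OSi flank the alkylated carbon and OEt ends para to it. It also needs chemoselectivity for the ynol ether over the isopropenyl group, secured by the far higher ketenophilicity of the silyl ynol ether; the bulky silyl group should keep 6 from rearranging to a silylketene at these temperatures.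

Step 6
Reactants: 12 5-ethoxy-2-(CbCH2)-3-(triisopropylsilyloxy)phenol
Product: 13 6-ethoxy-2-hydroxy-3-(CbCH2)-4-(triisopropylsilyloxy)benzaldehyde
Conditions: MgCl2, Et3N, (CH2O)n, MeCN, reflux
Reagents that add atoms: paraformaldehyde (formaldehyde) C=O
Why: Magnesium-phenoxide-mediated ortho-formylation (Casnati–Skattebøl): formaldehyde is delivered inside the magnesium chelate only ortho to the free hydroxyl, and the other ortho position is blocked, so the formyl group enters at the future C6. Silyl ether and alkene are inert to these conditions.

Step 7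
Reactants: 13 salicylaldehyde
Product: 15 5-ethoxy-8-(CbCH2)-7-(triisopropylsilyloxy)-2H-chromen-2-one (coumarin numbering), via ester ylide 14 (not isolated)
Conditions: Ph3P=C=C=O, toluene, 110 °C
Reagents that add atoms: (triphenylphosphoranylidene)ketene O=C=C=P(c1ccccc1)(c1ccccc1)c1ccccc1
Why: The phenol adds to the Bestmann ylide to give ester ylide 14, which closes the ring by intramolecular Wittig reaction with the ortho aldehyde. The intramolecular mode enforces the Z alkene of the coumarin under neutral conditions.

Step 8
Reactants: 15 coumarin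
Product: 16 (4S)-5-ethoxy-8-(CbCH2)-4-pentyl-7-(triisopropylsilyloxy)chroman-2-one
Conditions: n-C5H11MgBr, CuBr·SMe2 (5 mol%), 1-[2-(diphenylphosphino)ferrocenyl]ethyldicyclohexylphosphine (Josiphos, 6 mol%, enantiomer giving the (4S)-lactone), t-BuOMe, −72 °C; aq NH4Cl
Reagents that add atoms: n-pentylmagnesium bromide CCCCC[Mg]Br
Why: Copper-catalysed asymmetric conjugate addition of a Grignard reagent to a coumarin; the chiral ferrocenyl diphosphine–copper complex distinguishes the two faces of the planar lactone and should set the side-chain centre as 4S. At low temperature the catalysed 1,4-addition should outrun 1,2-addition to the lactone, and no ketone is yet present.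

Step 9
Reactants: 16 silyl ether
Product: 17 (4S)-5-ethoxy-7-hydroxy-8-(CbCH2)-4-pentylchroman-2-one
Conditions: TBAF, AcOH, THF, 0 °C
Reagents that add atoms: none
Why: Fluoride cleaves the aryl silyl ether; acetic acid buffers the phenoxide so that the lactone stays closed.

Step 10
Reactants: 17 phenol
Product: 18 (4S)-5-ethoxy-7-hydroxy-8-(CbCH2)-2-oxo-4-pentylchromane-6-carbaldehyde
Conditions: MgCl2, Et3N, (CH2O)n, THF, 65 °C
Reagents that add atoms: paraformaldehyde (formaldehyde) C=O
Why: Second magnesium-mediated ortho-formylation, now directed by the newly freed hydroxyl, whose only open ortho position is the future C4a. The aprotic medium and weakly nucleophilic magnesium alkoxides should leave the lactone closed.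

Step 11
Reactants: 18 salicylaldehyde
Product: 19 (4S)-5-ethoxy-7-hydroxy-6-[(E)-2-methylbut-2-enoyl]-8-(CbCH2)-4-pentylchroman-2-one
Conditions: but-2-yne (excess), [RhCl(cod)]2 (2.5 mol%), 1,1′-bis(diphenylphosphino)ferrocene (5 mol%), Na2CO3 (10 mol%), toluene, 80 °C, sealed tube
Reagents that add atoms: but-2-yne CC#CC
Why: Rhodium-catalysed, chelation-assisted hydroacylation of an internal alkyne by a salicylaldehyde: the phenoxide holds the acyl–rhodium hydride, which adds syn across but-2-yne and gives the (E)-tigloyl ketone without any acid. The isolated 1,1-disubstituted alkene should not compete with the alkyne.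

Step 12
Reactants: 19 o-tigloyl phenol
Product: 20 (4S)-5-ethoxy-4-pentyl-8-(CbCH2)chroman-2-one fused at C6–C7 to a cis-(2R,3S)-2,3-dimethyl-2,3-dihydropyran-4-one (ketone carbon on C6; ring oxygen on C7)
Conditions: quinine (20 mol%), chlorobenzene, rt
Reagents that add atoms: none
Why: Cinchona-alkaloid-catalysed intramolecular oxa-Michael addition of an o-tigloyl phenol: quinine binds phenol and enone and delivers oxygen to one face of the β-carbon, which by analogy with related o-tigloyl phloroglucinol-type phenols should set C2 as R. Kinetic protonation of the enol should give mainly the cis isomer. Only this hydroxyl is ortho to the ketone, the other neighbour being the ethyl ether.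

Step 13
Reactants: 20 cis-pyranone ethyl ether
Product: 21 (4S)-5-hydroxy-4-pentyl-8-(CbCH2)chroman-2-one fused at C6–C7 to a trans-(2R,3R)-2,3-dimethyl-2,3-dihydropyran-4-one (ketone carbon on C6; ring oxygen on C7)
Conditions: MgI2·OEt2, toluene, 60 °C; aq NH4Cl
Reagents that add atoms: none
Why: Magnesium iodide chelated between the ketone and the peri ethoxy oxygen activates the ether for SN2 attack of iodide on the ethyl group (chelation-controlled dealkylation ortho to a carbonyl). The same chelate promotes enolisation at C3, which should equilibrate to the diequatorial trans isomer without breaking the C2–O bond. Any acyl shift of the lactone to the new hydroxyl is without consequence, since both lactones give 22 in step 14.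

Step 14
Reactants: 21 hydroxy lactone
Product: 22 methyl (3S)-3-[(2R,3R)-5,7-dihydroxy-2,3-dimethyl-8-(CbCH2)-4-oxochroman-6-yl]octanoate
Conditions: K2CO3, MeOH, 0 °C to rt; pH 6 buffer
Reagents that add atoms: methanol CO
Why: Base-mediated methanolysis of the aryl ester (lactone) gives the methyl ester and frees O7–H. The phenoxide form of the 5-hydroxy ketone resists enolisation, which protects ring B. The product is used at once to avoid re-lactonisation.

Step 15
Reactants: 22 dihydroxy chromanone methyl ester
Product: 23 methyl (3S)-3-[(2R,3R,8R)-5-hydroxy-2,3-dimethyl-8-(CbCH2)-8-(3-methylbut-2-en-1-yl)-4,7-dioxo-3,4,7,8-tetrahydro-2H-chromen-6-yl]octanoate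
Conditions: tert-butyl prenyl carbonate, Pd2(dba)3·CHCl3 (2.5 mol%), (1R,2R)-N,N′-bis[2-(diphenylphosphino)benzoyl]cyclohexane-1,2-diamine (7.5 mol%), 1,4-dioxane, rt
Reagents that add atoms: tert-butyl (3-methylbut-2-en-1-yl) carbonate CC(C)=CCOC(=O)OC(C)(C)C
Why: Palladium-catalysed asymmetric allylic alkylation with dearomatisation (Tsuji–Trost): ionisation of the carbonate gives a π-prenyl palladium complex and tert-butoxide, which deprotonates the more acidic O7–H (para to the ketone). The phenoxide should attack through C8, the ortho carbon with the smaller (primary) substituent, at the unsubstituted allyl terminus. The chiral ligand pocket is relied on to select the ring face and hence 8R, as the existing centres are too remote to interfere.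

Step 16
Reactants: 23 methyl ester
Product: 24 (3S)-3-[(2R,3R,8R)-5-hydroxy-2,3-dimethyl-8-(CbCH2)-8-(3-methylbut-2-en-1-yl)-4,7-dioxo-3,4,7,8-tetrahydro-2H-chromen-6-yl]octanoic acid (CNP0208815.1)
Conditions: LiOH, THF/H2O, 0 °C to rt; then 1 M HCl to pH 3–4, 0 °C
Reagents that add atoms: lithium hydroxide [Li+].[OH-]
Why: Saponification of the unhindered methyl ester; under base ring A is present as its delocalised enolate, which should shield ring B from hydroxide and from retro-oxa-Michael opening. Cold, careful acidification avoids lactonisation and alkene protonation.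

## Compound list

1 | (1S,5S)-(−)-α-pinene | CC1=CC[C@H]2C[C@@H]1C2(C)C | starting material
2 | 2-[(1R,3R)-3-acetyl-2,2-dimethylcyclobutyl]acetic acid (cis-pinonic acid) | CC(=O)[C@@H]1C[C@H](CC(=O)O)C1(C)C | intermediate
3 | ethyl 2-[(1R,3R)-3-acetyl-2,2-dimethylcyclobutyl]acetate | CC(=O)[C@@H]1C[C@H](CC(=O)OCC)C1(C)C | intermediate
4 | ethyl 2-[(1R,3S)-2,2-dimethyl-3-(prop-1-en-2-yl)cyclobutyl]acetate | C=C(C)[C@@H]1C[C@H](CC(=O)OCC)C1(C)C | intermediate
5 | lithium 3-[(1R,3S)-2,2-dimethyl-3-(prop-1-en-2-yl)cyclobutyl]prop-1-yn-1-olate (not isolated) | [Li+].[O-]C#CC[C@H]1C[C@@H](C(C)=C)C1(C)C | intermediate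
6 | triisopropyl{[3-((1R,3S)-2,2-dimethyl-3-(prop-1-en-2-yl)cyclobutyl)prop-1-yn-1-yl]oxy}silane | CC(C)[Si](OC#CC[C@H]1C[C@@H](C(C)=C)C1(C)C)(C(C)C)C(C)C | intermediate
7 | 3-ethoxycyclobut-2-en-1-one | CCOC1=CC(=O)C1 | starting material
8 | 3-ethoxybuta-1,3-dien-1-one (vinylketene, not isolated) | C=C(OCC)C=C=O | intermediate
9 | 4-(1-ethoxyethenyl)-2-(CbCH2)-3-(triisopropylsilyloxy)cyclobut-2-en-1-one (both C4 epimers, not isolated) | C=C(OCC)C1C(=O)C(C[C@H]2C[C@@H](C(C)=C)C2(C)C)=C1O[Si](C(C)C)(C(C)C)C(C)C | intermediate
10 | (3E)-5-ethoxy-2-(CbCH2)-3-(triisopropylsilyloxy)hexa-1,3,5-trien-1-one (dienylketene, not isolated) | C=C(OCC)/C=C(O[Si](C(C)C)(C(C)C)C(C)C)\C(C[C@H]1C[C@@H](C(C)=C)C1(C)C)=C=O | intermediate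
11 | 5-ethoxy-2-(CbCH2)-3-(triisopropylsilyloxy)cyclohexa-2,4-dien-1-one (not isolated) | O=C1CC(OCC)=CC(O[Si](C(C)C)(C(C)C)C(C)C)=C1C[C@H]2C[C@@H](C(C)=C)C2(C)C | intermediate
12 | 5-ethoxy-2-(CbCH2)-3-(triisopropylsilyloxy)phenol | CCOc1cc(O)c(C[C@H]2C[C@@H](C(C)=C)C2(C)C)c(O[Si](C(C)C)(C(C)C)C(C)C)c1 | intermediate
13 | 6-ethoxy-2-hydroxy-3-(CbCH2)-4-(triisopropylsilyloxy)benzaldehyde | CCOc1cc(O[Si](C(C)C)(C(C)C)C(C)C)c(C[C@H]2C[C@@H](C(C)=C)C2(C)C)c(O)c1C=O | intermediate
14 | 3-ethoxy-2-formyl-6-(CbCH2)-5-(triisopropylsilyloxy)phenyl (triphenylphosphoranylidene)acetate (not isolated) | CCOc1cc(O[Si](C(C)C)(C(C)C)C(C)C)c(C[C@H]2C[C@@H](C(C)=C)C2(C)C)c(OC(=O)C=P(c2ccccc2)(c2ccccc2)c2ccccc2)c1C=O | intermediate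
15 | 5-ethoxy-8-(CbCH2)-7-(triisopropylsilyloxy)-2H-chromen-2-one | CCOc1cc(O[Si](C(C)C)(C(C)C)C(C)C)c(C[C@H]2C[C@@H](C(C)=C)C2(C)C)c2OC(=O)C=Cc12 | intermediate
16 | (4S)-5-ethoxy-8-(CbCH2)-4-pentyl-7-(triisopropylsilyloxy)chroman-2-one | CCOc1cc(O[Si](C(C)C)(C(C)C)C(C)C)c(C[C@H]2C[C@@H](C(C)=C)C2(C)C)c2OC(=O)C[C@H](CCCCC)c12 | intermediate
17 | (4S)-5-ethoxy-7-hydroxy-8-(CbCH2)-4-pentylchroman-2-one | CCOc1cc(O)c(C[C@H]2C[C@@H](C(C)=C)C2(C)C)c2OC(=O)C[C@H](CCCCC)c12 | intermediate
18 | (4S)-5-ethoxy-7-hydroxy-8-(CbCH2)-2-oxo-4-pentylchromane-6-carbaldehyde | CCOc1c(C=O)c(O)c(C[C@H]2C[C@@H](C(C)=C)C2(C)C)c2OC(=O)C[C@H](CCCCC)c12 | intermediate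
19 | (4S)-5-ethoxy-7-hydroxy-6-[(E)-2-methylbut-2-enoyl]-8-(CbCH2)-4-pentylchroman-2-one | CCOc1c(C(=O)/C(C)=C/C)c(O)c(C[C@H]2C[C@@H](C(C)=C)C2(C)C)c2OC(=O)C[C@H](CCCCC)c12 | intermediate
20 | (4S)-5-ethoxy-4-pentyl-8-(CbCH2)chroman-2-one fused at C6–C7 to cis-(2R,3S)-2,3-dimethyl-2,3-dihydropyran-4-one | CCOc1c2c(O[C@H](C)[C@H](C)C2=O)c(C[C@H]3C[C@@H](C(C)=C)C3(C)C)c2OC(=O)C[C@H](CCCCC)c12 | intermediate
21 | (4S)-5-hydroxy-4-pentyl-8-(CbCH2)chroman-2-one fused at C6–C7 to trans-(2R,3R)-2,3-dimethyl-2,3-dihydropyran-4-one | Oc1c2c(O[C@H](C)[C@@H](C)C2=O)c(C[C@H]3C[C@@H](C(C)=C)C3(C)C)c2OC(=O)C[C@H](CCCCC)c12 | intermediate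
22 | methyl (3S)-3-[(2R,3R)-5,7-dihydroxy-2,3-dimethyl-8-(CbCH2)-4-oxochroman-6-yl]octanoate | COC(=O)C[C@H](CCCCC)c1c(O)c(C[C@H]2C[C@@H](C(C)=C)C2(C)C)c2O[C@H](C)[C@@H](C)C(=O)c2c1O | intermediate
23 | methyl (3S)-3-[(2R,3R,8R)-5-hydroxy-2,3-dimethyl-8-(CbCH2)-8-(3-methylbut-2-en-1-yl)-4,7-dioxo-3,4,7,8-tetrahydro-2H-chromen-6-yl]octanoate | C=C(C)[C@@H]1C[C@H](C[C@@]2(CC=C(C)C)C(=O)C([C@@H](CCCCC)CC(=O)OC)=C(O)C3=C2O[C@H](C)[C@@H](C)C3=O)C1(C)C | intermediate
24 | (3S)-3-[(2R,3R,8R)-5-hydroxy-2,3-dimethyl-8-(CbCH2)-8-(3-methylbut-2-en-1-yl)-4,7-dioxo-3,4,7,8-tetrahydro-2H-chromen-6-yl]octanoic acid (CNP0208815.1) | C=C(C)[C@@H]1C[C@H](C[C@@]2(CC=C(C)C)C(=O)C([C@@H](CCCCC)CC(=O)O)=C(O)C3=C2O[C@H](C)[C@@H](C)C3=O)C1(C)C | target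

## Step count and least certain steps

Total: 16 steps. Longest linear sequence: 16 steps (1 to 24); 7 enters at step 5 as purchased.

**Step 5 (key step).** The most likely failure is a mismatch of thermal windows: oligomerisation of the vinylketene before capture, or a silyl shift in the ynol ether at the temperature needed to open the vinylcyclobutenone. Fallback: generate the same vinylketene at room temperature by photochemical Wolff rearrangement of the diazo ketone 1-diazo-3-ethoxybut-3-en-2-one F1 in the presence of 6 (the diazo-ketone version of the benzannulation), then warm only to finish the electrocyclic steps. This sets out from 6 and returns at 12.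

**Step 15.** Facial selectivity may be poor because the two flanks of C8 (C7–O and C8a–O) are sterically alike. Alkylation at C6 or at oxygen, or a second alkylation of the acidic product, may also compete. Fallback: uncatalysed C-prenylation of 22 with prenyl bromide and NaOMe in MeOH at 0 °C (the classical alkylation of acylphloroglucinols), then chromatographic separation of 23 from its diastereomer, the C8 epimer of 23 F2. This sets out from 22 and returns at 23.

**Step 8.** The peri ethoxy group and two donor oxygens may slow the conjugate addition until 1,2-addition to the lactone takes over, and the level of induction on a 5-alkoxycoumarin is untested. Fallback, in which the centre is set by hydride instead of by the alkyl group: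
- esterify 12 with oct-2-ynoic acid (DCC, DMAP) to the aryl ester 5-ethoxy-2-(CbCH2)-3-(triisopropylsilyloxy)phenyl oct-2-ynoate F3;
- close it by gold-catalysed intramolecular hydroarylation ([Au(NCMe){P(t-Bu)2(biphenyl-2-yl)}]SbF6, CH2Cl2) to 5-ethoxy-8-(CbCH2)-4-pentyl-7-(triisopropylsilyloxy)-2H-chromen-2-one F4;
- reduce it by copper hydride asymmetric conjugate reduction (Cu(OAc)2, (R)-DTBM-SEGPHOS, polymethylhydrosiloxane, t-BuOH).

This sets out from 12 and returns at 16.

**Step 13.** De-ethylation may be incomplete under conditions mild enough for the two alkenes, or hydrogen iodide may add to them. Fallback, which keeps the ethyl ether to the end: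
- K2CO3/MeOH opens the lactone of 20 and equilibrates C3, giving methyl (3S)-3-[(2R,3R)-5-ethoxy-7-hydroxy-2,3-dimethyl-8-(CbCH2)-4-oxochroman-6-yl]octanoate F5;
- the prenylation of step 15 gives the neutral vinylogous ester methyl (3S)-3-[(2R,3R,8R)-5-ethoxy-2,3-dimethyl-8-(CbCH2)-8-(3-methylbut-2-en-1-yl)-4,7-dioxo-3,4,7,8-tetrahydro-2H-chromen-6-yl]octanoate F6, which cannot be alkylated twice;
- LiOH at 0 °C followed by dilute aqueous HCl in THF hydrolyses the ester and then the vinylogous ester.

This sets out from 20 and returns at 24.

**Step 11.** With the aldehyde wedged between OH and OEt, decarbonylation of the acyl–rhodium hydride or uncatalysed (non-selective) ring closure of the product at the reaction temperature may compete. Fallback: Nozaki–Hiyama–Kishi addition of (E)-2-bromobut-2-ene to 18 (CrCl2, NiCl2 cat., DMF), which tolerates the lactone, gives (4S)-5-ethoxy-7-hydroxy-6-[(E)-1-hydroxy-2-methylbut-2-en-1-yl]-8-(CbCH2)-4-pentylchroman-2-one F7; oxidation with MnO2 gives the ketone. This sets out from 18 and returns at 19.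

## Further compounds

F1 | step 5 | 1-diazo-3-ethoxybut-3-en-2-one | C=C(OCC)C(=O)C=[N+]=[N-]
F2 | step 15 | methyl (3S)-3-[(2R,3R,8S)-5-hydroxy-2,3-dimethyl-8-(CbCH2)-8-(3-methylbut-2-en-1-yl)-4,7-dioxo-3,4,7,8-tetrahydro-2H-chromen-6-yl]octanoate (C8 epimer of 23) | C=C(C)[C@@H]1C[C@H](C[C@]2(CC=C(C)C)C(=O)C([C@@H](CCCCC)CC(=O)OC)=C(O)C3=C2O[C@H](C)[C@@H](C)C3=O)C1(C)C
F3 | step 8 | 5-ethoxy-2-(CbCH2)-3-(triisopropylsilyloxy)phenyl oct-2-ynoate | CCOc1cc(OC(=O)C#CCCCCC)c(C[C@H]2C[C@@H](C(C)=C)C2(C)C)c(O[Si](C(C)C)(C(C)C)C(C)C)c1
F4 | step 8 | 5-ethoxy-8-(CbCH2)-4-pentyl-7-(triisopropylsilyloxy)-2H-chromen-2-one | CCCCCC1=CC(=O)Oc2c(C[C@H]3C[C@@H](C(C)=C)C3(C)C)c(O[Si](C(C)C)(C(C)C)C(C)C)cc(OCC)c12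
F5 | step 13 | methyl (3S)-3-[(2R,3R)-5-ethoxy-7-hydroxy-2,3-dimethyl-8-(CbCH2)-4-oxochroman-6-yl]octanoate | COC(=O)C[C@H](CCCCC)c1c(O)c(C[C@H]2C[C@@H](C(C)=C)C2(C)C)c2O[C@H](C)[C@@H](C)C(=O)c2c1OCC
F6 | step 13 | methyl (3S)-3-[(2R,3R,8R)-5-ethoxy-2,3-dimethyl-8-(CbCH2)-8-(3-methylbut-2-en-1-yl)-4,7-dioxo-3,4,7,8-tetrahydro-2H-chromen-6-yl]octanoate | C=C(C)[C@@H]1C[C@H](C[C@@]2(CC=C(C)C)C(=O)C([C@@H](CCCCC)CC(=O)OC)=C(OCC)C3=C2O[C@H](C)[C@@H](C)C3=O)C1(C)C
F7 | step 11 | (4S)-5-ethoxy-7-hydroxy-6-[(E)-1-hydroxy-2-methylbut-2-en-1-yl]-8-(CbCH2)-4-pentylchroman-2-one (both carbinol epimers) | CCOc1c(C(O)/C(C)=C/C)c(O)c(C[C@H]2C[C@@H](C(C)=C)C2(C)C)c2OC(=O)C[C@H](CCCCC)c12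
A1 | alternative 1 | 2,2-dimethyl-3-(arylmethyl)cyclobutanone tripivalate | CC(C)(C)C(=O)Oc1cc(OC(=O)C(C)(C)C)c(C[C@H]2CC(=O)C2(C)C)c(OC(=O)C(C)(C)C)c1
A2 | alternative 1 | 2-allylbenzene-1,3,5-triyl tripivalate | C=CCc1c(OC(=O)C(C)(C)C)cc(OC(=O)C(C)(C)C)cc1OC(=O)C(C)(C)C
A3 | alternative 1 | 1-(trans-2,5-dimethylpyrrolidin-1-yl)-2-methylpropan-1-one (one enantiomer, hand not drawn) | CC(C)C(=O)N1C(C)CCC1C
A4 | alternative 2 | enol lactone of the target (lactone through O5) | C=C(C)[C@@H]1C[C@H](C[C@@]2(CC=C(C)C)C(=O)C3=C(OC(=O)C[C@@H]3CCCCC)C3=C2O[C@H](C)[C@@H](C)C3=O)C1(C)C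
A5 | alternative 2 | acetaldehyde | CC=O
A6 | alternative 3 | 4-pentyl-dihydrocoumarin-fused pyranone (identical with 21) | O=C1C[C@H](CCCCC)c2c(O1)c(C[C@H]1C[C@@H](C(C)=C)C1(C)C)c1O[C@H](C)[C@@H](C)C(=O)c1c2O
A7 | alternative 3 | (2R,3R)-5,7-dihydroxy-2,3-dimethyl-8-(CbCH2)chroman-4-one | C=C(C)[C@@H]1C[C@H](Cc2c(O)cc(O)c3C(=O)[C@H](C)[C@@H](C)Oc23)C1(C)C
A8 | alternative 3 | (E)-oct-2-enal | CCCCC/C=C/C=O
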